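**Retrosynthetic overview**
1. The target comes from the 1β,6α-diacetoxy-drim-7-ene-11,12-dial 14 by α-face hydroxylation at C9 (Rubottom oxidation of the only enolisable aldehyde).
2. The 6α-oxygen and the C7–C8 double bond come from the Δ6 bis-formyl decalin 11 by α-epoxidation and E1cB opening (allylic transposition), then acetylation.
3. Decalin 11 comes from the acyclic triene dial 10 by one intramolecular Diels–Alder reaction: ring A (C5–C10 bond, closed through the four-carbon tether) and ring B (C8–C9 bond) form together, with no ring present before this step.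
4. Triene 10 comes from the γ-acetoxy enal 8 and sorbaldehyde (ene–diene cross-metathesis); 8 comes from an alkyl iodide and a C5 enal acetal by catalytic asymmetric alkylzinc addition, which sets C1, the only stereocentre made by a reagent.

Assumption: the SMILES is read, in drimane numbering, as 1β,6α-diacetoxy-9α-hydroxydrim-7-ene-11,12-dial with 5α-H and 10β-CH3, i.e. (1S,4S,4aR,5R,8aS) as a naphthalene, and the carotenoid C5 building block (E)-4,4-dimethoxy-2-methylbut-2-enal is taken as a purchasable bulk chemical.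

**Route**

Step 1
Reactants: 1 methyl 3,3-dimethylpent-4-enoate
Product: 2 3,3-dimethylpent-4-en-1-ol
Conditions: LiAlH4, Et2O, 0 °C to rt
Reagents that add atoms: none
Why: Hydride reduction of the ester to the primary alcohol, the isolated vinyl group being inert; no stereocentre.

Step 2
Reactants: 2 3,3-dimethylpent-4-en-1-ol
Product: 3 5-iodo-3,3-dimethylpent-1-ene
Conditions: I2, PPh3, imidazole, CH2Cl2, 0 °C to rt
Reagents that add atoms: iodine [I][I]
Why: Appel-type iodination (Garegg–Samuelsson conditions), an SN2 displacement of the alkoxyphosphonium by iodide at the unhindered primary carbon; no stereocentre.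

Step 3
Reactants: 3 5-iodo-3,3-dimethylpent-1-ene; 4 (E)-4,4-dimethoxy-2-methylbut-2-enal
Product: 8 (2E,4R)-3,7,7-trimethyl-1-oxonona-2,8-dien-4-yl acetate, via dialkylzinc 5 (not isolated), via zinc alkoxide 6 (not isolated), via acetate acetal 7 (not isolated)
Conditions: 3, Et2Zn, CuI (cat.), neat, 50 °C, then vacuum; Ti(OiPr)4, (1S,2S)-1,2-bis(trifluoromethanesulfonamido)cyclohexane (8 mol%), toluene, −20 °C, 4; Ac2O, DMAP, 0 °C to rt; 1 M HCl, THF, rt
Reagents that add atoms: acetic anhydride CC(=O)OC(C)=O; water O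
Why: Iodine–zinc exchange gives the functionalised dialkylzinc, whose Ti(OiPr)4/bis-sulfonamide-catalysed enantioselective 1,2-addition (Yoshioka–Ohno–Knochel) to the α-methyl enal is delivered to the Re face by the (S,S)-ligand and so sets the (R)-carbinol centre (drimane C1); the alkoxide is trapped as its acetate and the acidic work-up hydrolyses the allylic dimethyl acetal to the (E)-enal.

Step 4
Reactants: 8 (2E,4R)-3,7,7-trimethyl-1-oxonona-2,8-dien-4-yl acetate; 9 (2E,4E)-hexa-2,4-dienal
Product: 10 (2E,4E,9R,10E)-6,6,10-trimethyl-1,12-dioxododeca-2,4,10-trien-9-yl acetate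
Conditions: second-generation Hoveyda–Grubbs catalyst (C31H38Cl2N2ORu, 5 mol%), 9 (4 equiv), CH2Cl2, 40 °C
Reagents that add atoms: none
Why: Ene–diene olefin cross-metathesis in which the quaternary-allylic terminal olefin cannot homodimerise and the electron-poor dienal reacts only at its distal 4,5-double bond (propene is lost); the quaternary neighbour enforces the new E-alkene, the trisubstituted enal of 8 is a spectator and no stereocentre is touched.

Step 5
Reactants: 10 (2E,4E,9R,10E)-6,6,10-trimethyl-1,12-dioxododeca-2,4,10-trien-9-yl acetate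
Product: 11 1β-acetoxy-5αH-drim-6-ene-11,12-dial (trans-decalin; 8β-CHO; 9β-CHO; 10β-CH3)
Conditions: toluene (0.005 M), BHT (cat.), 170 °C, sealed tube
Reagents that add atoms: none
Why: Thermal type 1 intramolecular Diels–Alder reaction of a 1,7,9-decatriene that closes rings A and B at once through a chair-like tether with the dienophile formyl group endo (trans ring fusion; 9β-CHO cis to 10β-CH3 from the E-enal; 8β-CHO from the E,E-diene) and with the C1 acetoxy group pseudo-equatorial and anti to the forming C5–C10 bond (Felkin-type, least allylic strain), so the single C1 centre fixes C5, C8, C9 and C10.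

Step 6
Reactants: 11 1β-acetoxy-5αH-drim-6-ene-11,12-dial
Product: 13 1β-acetoxy-6α-hydroxy-9αH-drim-7-ene-11,12-dial, via epoxide 12 (not isolated)
Conditions: DMDO, acetone, −20 to 0 °C; evaporate; Et3N, CH2Cl2, 0 °C to rt
Reagents that add atoms: dimethyldioxirane CC1(C)OO1
Why: Dimethyldioxirane epoxidises the only unconjugated alkene from the α face (the β face is screened by the axial 4β- and 10β-methyl groups and the 8β-formyl group) and amine-induced E1cB opening of the β,γ-epoxy aldehyde gives the γ-hydroxy enal, so the 6α-oxygen keeps its configuration while the double bond moves to C7–C8 (any epimerisation at C9 is erased in step 8).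

Step 7
Reactants: 13 1β-acetoxy-6α-hydroxy-9αH-drim-7-ene-11,12-dial
Product: 14 1β,6α-diacetoxy-9αH-drim-7-ene-11,12-dial
Conditions: Ac2O, pyridine, CH2Cl2, 0 °C to rt
Reagents that add atoms: acetic anhydride CC(=O)OC(C)=O
Why: Acylation of the secondary allylic 6α-alcohol under mild base without DMAP so that the C11 aldehyde is not enol-acetylated; the C6 configuration is retained.

Step 8
Reactants: 14 1β,6α-diacetoxy-9αH-drim-7-ene-11,12-dial
Product: 17 (1S,4S,4aR,5R,8aS)-3,4-diformyl-4-hydroxy-4a,8,8-trimethyl-1,4,4a,5,6,7,8,8a-octahydronaphthalene-1,5-diyl diacetate, via silyl enol ether 15 (not isolated), via silyloxy aldehyde 16 (not isolated)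
Conditions: TMSOTf, Et3N, CH2Cl2, −78 to 0 °C; DMDO, acetone, −40 to 0 °C; aq. citric acid, THF, rt
Reagents that add atoms: dimethyldioxirane CC1(C)OO1
Why: Rubottom oxidation in which soft enolisation silylates the only enolisable aldehyde (C11; C12 is an enal), dimethyldioxirane epoxidises the electron-rich enol ether from the α face anti to the angular 10β-methyl group, a 1,4-silyl shift gives the 9α-silyloxy aldehyde and mild acid frees the tertiary 9α-alcohol.

**Compound list**
1 | methyl 3,3-dimethylpent-4-enoate | COC(=O)CC(C)(C)C=C | starting material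
2 | 3,3-dimethylpent-4-en-1-ol | OCCC(C)(C)C=C | intermediate
3 | 5-iodo-3,3-dimethylpent-1-ene | ICCC(C)(C)C=C | intermediate
4 | (E)-4,4-dimethoxy-2-methylbut-2-enal | COC(OC)/C=C(\C)C=O | starting material
5 | dialkylzinc: bis(3,3-dimethylpent-4-en-1-yl)zinc | C=CC(C)(C)CC[Zn]CCC(C)(C)C=C | intermediate
6 | zinc alkoxide: (3,3-dimethylpent-4-en-1-yl)zinc (2E,4R)-1,1-dimethoxy-3,7,7-trimethylnona-2,8-dien-4-olate | C=CC(C)(C)CC[C@@H](O[Zn]CCC(C)(C)C=C)/C(C)=C/C(OC)OC | intermediate
7 | acetate acetal: (2E,4R)-1,1-dimethoxy-3,7,7-trimethylnona-2,8-dien-4-yl acetate | C=CC(C)(C)CC[C@@H](OC(C)=O)/C(C)=C/C(OC)OC | intermediate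
8 | (2E,4R)-3,7,7-trimethyl-1-oxonona-2,8-dien-4-yl acetate | C=CC(C)(C)CC[C@@H](OC(C)=O)/C(C)=C/C=O | intermediate
9 | (2E,4E)-hexa-2,4-dienal (sorbaldehyde) | C/C=C/C=C/C=O | starting material
10 | (2E,4E,9R,10E)-6,6,10-trimethyl-1,12-dioxododeca-2,4,10-trien-9-yl acetate | O=C/C=C/C=C/C(C)(C)CC[C@@H](OC(C)=O)/C(C)=C/C=O | intermediate
11 | 1β-acetoxy-5αH-drim-6-ene-11,12-dial (8β-CHO, 9β-CHO, 10β-CH3, trans-decalin) | C1=C[C@H](C=O)[C@H](C=O)[C@@]2(C)[C@H](OC(C)=O)CCC(C)(C)[C@H]12 | intermediate
12 | epoxide: 1β-acetoxy-6α,7α-epoxy-5αH-drimane-11,12-dial | [C@@H]13O[C@H]3[C@H](C=O)[C@H](C=O)[C@@]2(C)[C@H](OC(C)=O)CCC(C)(C)[C@H]12 | intermediate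
13 | 1β-acetoxy-6α-hydroxy-9αH-drim-7-ene-11,12-dial | O[C@H]1C=C(C=O)[C@H](C=O)[C@@]2(C)[C@H](OC(C)=O)CCC(C)(C)[C@H]12 | intermediate
14 | 1β,6α-diacetoxy-9αH-drim-7-ene-11,12-dial | CC(=O)O[C@H]1C=C(C=O)[C@H](C=O)[C@@]2(C)[C@H](OC(C)=O)CCC(C)(C)[C@H]12 | intermediate
15 | silyl enol ether: 1β,6α-diacetoxy-11-(trimethylsilyloxy)drima-7,9(11)-dien-12-al (enol ether geometry not defined) | CC(=O)O[C@H]1C=C(C=O)C(=CO[Si](C)(C)C)[C@@]2(C)[C@H](OC(C)=O)CCC(C)(C)[C@H]12 | intermediate
16 | silyloxy aldehyde: 1β,6α-diacetoxy-9α-(trimethylsilyloxy)drim-7-ene-11,12-dial | CC(=O)O[C@H]1C=C(C=O)[C@](O[Si](C)(C)C)(C=O)[C@@]2(C)[C@H](OC(C)=O)CCC(C)(C)[C@H]12 | intermediate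
17 | 1β,6α-diacetoxy-9α-hydroxydrim-7-ene-11,12-dial | CC(=O)O[C@H]1C=C(C=O)[C@](O)(C=O)[C@@]2(C)[C@H](OC(C)=O)CCC(C)(C)[C@H]12 | target

**Step count and risks**

Total step count: 8. Longest linear sequence: 8 (1 → 2 → 3 → 8 → 10 → 11 → 13 → 14 → 17).

Step 5 is the most likely to fail. The diene carries a formyl acceptor, so the cycloaddition is electronically mismatched and needs forcing conditions, and the trans ring fusion and facial control rest on analogy. The fallback makes the diene electron-neutral and sets out from 8 and 9. Sorbaldehyde 9 is converted with HC(OMe)3 and pyridinium p-toluenesulfonate in MeOH into (2E,4E)-1,1-dimethoxyhexa-2,4-diene F3. Cross-metathesis of 8 with this acetal (same ruthenium catalyst) gives (2E,4R,8E,10E)-12,12-dimethoxy-3,7,7-trimethyl-1-oxododeca-2,8,10-trien-4-yl acetate F4, in which only the dienophile is activated. Its normal-demand intramolecular Diels–Alder reaction (toluene, 130 °C) gives 1β-acetoxy-12,12-dimethoxy-5αH-drim-6-en-11-al F5. Oxalic acid on wet silica gel then frees the C12 aldehyde and the sequence comes back to the route at 11.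

Step 4 is the second risk. The quaternary-allylic olefin is slow in metathesis and the dienal could also be cut at its 2,3-double bond. The fallback builds the diene in two stages on the acetal and sets out from 7, isolated by quenching step 3 with aqueous NH4Cl in place of HCl. Cross-metathesis with (E)-but-2-enal (same catalyst) gives (2E,4R,8E)-1,1-dimethoxy-3,7,7-trimethyl-10-oxodeca-2,8-dien-4-yl acetate F1. Wittig reaction with Ph3P=CHCHO (toluene, 80 °C) gives (2E,4R,8E,10E)-1,1-dimethoxy-3,7,7-trimethyl-12-oxododeca-2,8,10-trien-4-yl acetate F2. 1 M HCl in THF then unmasks the enal and the sequence comes back to the route at 10.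

Step 8 is the third risk. Silylation could take the dienol ether of the C12 enal instead, and the oxidant could attack the hindered tetrasubstituted enol ether poorly. The fallback replaces enol ether oxidation by direct C–H hydroxylation and sets out from 14. SeO2 in dioxane at 80 °C hydroxylates the doubly activated (allylic and α-formyl) C9–H from the α face by an ene/[2,3]-shift sequence that leaves the C7–C8 double bond in place. No new compound is made on the way (F0) and the sequence comes back to the route at 17.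

**Further compounds**
F1 | step 4 | (2E,4R,8E)-1,1-dimethoxy-3,7,7-trimethyl-10-oxodeca-2,8-dien-4-yl acetate | O=C/C=C/C(C)(C)CC[C@@H](OC(C)=O)/C(C)=C/C(OC)OC
F2 | step 4 | (2E,4R,8E,10E)-1,1-dimethoxy-3,7,7-trimethyl-12-oxododeca-2,8,10-trien-4-yl acetate | O=C/C=C/C=C/C(C)(C)CC[C@@H](OC(C)=O)/C(C)=C/C(OC)OC
F3 | step 5 | (2E,4E)-1,1-dimethoxyhexa-2,4-diene | C/C=C/C=C/C(OC)OC
F4 | step 5 | (2E,4R,8E,10E)-12,12-dimethoxy-3,7,7-trimethyl-1-oxododeca-2,8,10-trien-4-yl acetate | COC(OC)/C=C/C=C/C(C)(C)CC[C@@H](OC(C)=O)/C(C)=C/C=O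
F5 | step 5 | 1β-acetoxy-12,12-dimethoxy-5αH-drim-6-en-11-al | C1=C[C@H](C(OC)OC)[C@H](C=O)[C@@]2(C)[C@H](OC(C)=O)CCC(C)(C)[C@H]12
F0 | step 8 | none | none
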